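Ring numbering: C1(=CH2), C2=C3, C4(Me2), C5(O-acyl), C6, C7, C8(Me)=C9, C10, C11.
Cuts, in order: vanillate acyl–O bond at C5; C5–H (back to the ketone); C6–C7, reopened with CO2 inserted as C6–C(=O)–O–C7; lactone acyl–O bond; C5–C6; C1–C2; C7–OH.
Enabling feature: a C5 ketone next to quaternary C4 can enolise only towards C6, and C6 is bonded to C7, the unsubstituted end of the C7–C8(Me)=C9 allyl unit. C6–C7 is therefore an enolate/π-allyl bond, and the 11-membered carbocycle can be reached from a 13-membered allyl β-keto lactone by loss of CO2.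
Forward: a C8 ketone supplies C7–C11, C1 and the exocyclic CH2; a Heck reaction adds C2–C5; Meldrum's acid adds C6 and the carbon later lost as CO2. The 13-membered lactone closes first, then contracts to the 11-membered ring.
Stereochemistry: both E alkenes come from substrate-controlled steps (allylic oxidation, Heck). The only stereocentre, C5 (R), is set by catalyst-controlled ketone reduction and kept by O-acylation.

Key step: step 8

Assumption: the planar-chiral conformers of the eleven-membered trienone interconvert rapidly at the reduction temperature, so the reduction catalyst alone decides the configuration at C5.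

Step 1
Reactants: 1 6-methylhept-5-en-2-one
Product: 2 (E)-7-hydroxy-6-methylhept-5-en-2-one
Conditions: SeO2 (cat.), t-BuOOH, salicylic acid (cat.), CH2Cl2, 0 °C to rt
Reagents that add atoms: tert-butyl hydroperoxide, CC(C)(C)OO (terminal source of the new oxygen, relayed by selenium dioxide, O=[Se]=O)
Why: Selenium dioxide allylic oxidation (ene reaction, then [2,3]-sigmatropic shift, run catalytically) hydroxylates the E methyl group of a gem-dimethyl trisubstituted alkene, which fixes the later C8=C9 geometry, while the methyl ketone is left alone under these mild conditions and any over-oxidised enal is removed by chromatography.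

Step 2
Reactants: 2 (E)-7-hydroxy-6-methylhept-5-en-2-one
Product: 3 (E)-7-(tert-butyldimethylsilyloxy)-6-methylhept-5-en-2-one
Conditions: TBSCl, imidazole, CH2Cl2, 0 °C to rt
Reagents that add atoms: tert-butyldimethylsilyl chloride, CC(C)(C)[Si](C)(C)Cl
Why: Standard silyl ether formation masks the primary allylic hydroxyl as a group that tolerates strong base, offers Pd(0) no ionisable leaving group and survives carbodiimide activation.

Step 3
Reactants: 3 (E)-7-(tert-butyldimethylsilyloxy)-6-methylhept-5-en-2-one
Product: 5 (5E)-7-(tert-butyldimethylsilyloxy)-6-methylhepta-1,5-dien-2-yl trifluoromethanesulfonate, via potassium enolate 4 (not isolated)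
Conditions: KHMDS, THF, −78 °C; then N-(5-chloro-2-pyridyl)triflimide, −78 °C
Reagents that add atoms: N-(5-chloro-2-pyridyl)bis(trifluoromethanesulfonimide), FC(F)(F)S(=O)(=O)N(c1ccc(Cl)cn1)S(=O)(=O)C(F)(F)F; potassium hexamethyldisilazide, C[Si](C)(C)[N-][Si](C)(C)C.[K+] (potassium of 4 only)
Why: Kinetic deprotonation of a methyl ketone by a bulky amide base occurs at the methyl group, and O-sulfonylation with the reactive pyridyl triflimide at the same temperature traps the enolate as the 1-alken-2-yl triflate before it can equilibrate (enol triflate synthesis).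

Step 4
Reactants: 5 (5E)-7-(tert-butyldimethylsilyloxy)-6-methylhepta-1,5-dien-2-yl trifluoromethanesulfonate; 6 2,2-dimethylbut-3-enoic acid (excess)
Product: 7 (3E,8E)-10-(tert-butyldimethylsilyloxy)-2,2,9-trimethyl-5-methylidenedeca-3,8-dienoic acid
Conditions: Pd(OAc)2 (cat.), P(o-tol)3 (cat.), Et3N, MeCN, 80 °C
Reagents that add atoms: none
Why: Mizoroki–Heck reaction in which the alkenylpalladium species adds to the unhindered CH2 terminus of the alkene, and quaternary C4 leaves only a C2 hydrogen for syn β-hydride elimination, so the E C2=C3 bond of the 2-substituted diene should form without positional isomers while the acid reacts as its ammonium salt.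

Step 5
Reactants: 7 (3E,8E)-10-(tert-butyldimethylsilyloxy)-2,2,9-trimethyl-5-methylidenedeca-3,8-dienoic acid; 8 Meldrum's acid (2,2-dimethyl-1,3-dioxane-4,6-dione)
Product: 9 5-[(3E,8E)-10-(tert-butyldimethylsilyloxy)-1-hydroxy-2,2,9-trimethyl-5-methylidenedeca-3,8-dien-1-ylidene]-2,2-dimethyl-1,3-dioxane-4,6-dione
Conditions: DCC, DMAP, CH2Cl2, 0 °C to rt; cold aq. KHSO4 wash
Reagents that add atoms: none
Why: Carbodiimide/DMAP C-acylation of Meldrum's acid, which also works for α,α-disubstituted acids, forms C5–C6 and installs the future lactone carbonyl in latent form as the enolised acyl Meldrum's acid.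

Step 6
Reactants: 9 silyl-protected acyl Meldrum's acid
Product: 10 5-[(3E,8E)-1,10-dihydroxy-2,2,9-trimethyl-5-methylidenedeca-3,8-dien-1-ylidene]-2,2-dimethyl-1,3-dioxane-4,6-dione
Conditions: HF·pyridine, THF, 0 °C; used without chromatography
Reagents that add atoms: none
Why: Fluoride-mediated desilylation in a mildly acidic medium frees the primary allylic alcohol, and at 0 °C the acyl Meldrum's acid, which reacts with alcohols only on heating, should stay intact.

Step 7
Reactants: 10 hydroxy acyl Meldrum's acid
Product: 12 (6E,11E)-5,5,12-trimethyl-8-methylidene-1-oxacyclotrideca-6,11-diene-2,4-dione, via acylketene 11 (not isolated)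
Conditions: toluene, reflux, syringe-pump addition (final ca. 1 mM)
Reagents that add atoms: none
Why: Thermal fragmentation of the acyl Meldrum's acid with loss of acetone and CO2 gives the acylketene, and its capture by the distal hydroxyl at high dilution is the known acylketene macrolactonisation, which is fast and neutral and is helped here by the gem-dimethyl group and the sp2 units that restrict the chain.

Step 8
Reactants: 12 (6E,11E)-5,5,12-trimethyl-8-methylidene-1-oxacyclotrideca-6,11-diene-2,4-dione
Product: 13 (3E,8E)-2,2,9-trimethyl-5-methylidenecycloundeca-3,8-dien-1-one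
Conditions: Pd2(dba)3·CHCl3 (cat.), PPh3 (cat.), THF, 50 °C, syringe-pump addition (ca. 2 mM)
Reagents that add atoms: none
Why: Pd(0) ionises the allylic C7–O bond of 12 to a syn η3-allylpalladium unit over C7–C8–C9 that remains tethered to the β-keto carboxylate; CO2 is lost, C6 (the only carbon that can become nucleophilic, since C4 has no hydrogen) bonds to C7, Pd(0) is released, and the order of decarboxylation and C–C bond formation does not change the product. The closest known reaction types are the decarboxylative Tsuji–Trost allylation of acyclic allyl β-keto esters and the π-allylpalladium closure of medium and large carbocycles by β-dicarbonyl nucleophiles; the ring-contracting use on a lactone is only thinly documented, so this is a demanding application of known reactivity. The one ring formed, the eleven-membered carbocycle, closes in the endo mode with respect to the allyl unit: attack at the far, unsubstituted terminus C7 places C8=C9 inside the ring and removes the O–C(=O) link from the 13-membered ring. No stereocentre arises, and the E geometry of C8=C9 is inherited because the E ester gives the syn complex and attack at C7 returns the E alkene. The step needs C7 over C9 attack, C- over O-allylation, and cyclisation over oligomerisation or β-hydride loss: C7 is primary and open, whereas attack at secondary C9 would build a nine-membered ring around the E C2=C3 bond, an O-allylated enol ether would re-ionise under Pd(0) and return to the C-alkylation channel, and slow addition at high dilution with a phosphine-rich catalyst in THF favours reaction within one chain.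

Step 9
Reactants: 13 (3E,8E)-2,2,9-trimethyl-5-methylidenecycloundeca-3,8-dien-1-one
Product: 14 (1R,3E,8E)-2,2,9-trimethyl-5-methylidenecycloundeca-3,8-dien-1-ol
Conditions: (S)-Me-CBS oxazaborolidine (cat.), catecholborane, toluene, −78 to −40 °C; MeOH, then aq. NaOH wash
Reagents that add atoms: none
Why: Corey–Bakshi–Shibata reduction in which the ketone binds the catalyst boron on the side of the small C6 methylene, away from quaternary C4, so hydride reaches the face giving the R carbinol (the same sense as tert-alkyl and aryl methyl ketones with the S catalyst), and catecholborane at low temperature should leave the three alkenes untouched.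

Step 10
Reactants: 15 vanillic acid (4-hydroxy-3-methoxybenzoic acid)
Product: 17 4-(tert-butyldimethylsilyloxy)-3-methoxybenzoic acid, via bis-silylated vanillic acid 16 (not isolated)
Conditions: TBSCl (excess), imidazole, DMF, rt; then AcOH–THF–H2O, rt
Reagents that add atoms: tert-butyldimethylsilyl chloride, CC(C)(C)[Si](C)(C)Cl
Why: Exhaustive silylation followed by selective hydrolysis of the much more labile silyl ester leaves the aryl silyl ether, a phenol mask that cannot transfer an acyl group in the esterification.

Step 11
Reactants: 17 4-(tert-butyldimethylsilyloxy)-3-methoxybenzoic acid; 14 (1R,3E,8E)-2,2,9-trimethyl-5-methylidenecycloundeca-3,8-dien-1-ol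
Product: 19 (1R,3E,8E)-2,2,9-trimethyl-5-methylidenecycloundeca-3,8-dien-1-yl 4-(tert-butyldimethylsilyloxy)-3-methoxybenzoate, via acid chloride 18 (not isolated)
Conditions: 17, (COCl)2, DMF (cat.), CH2Cl2, 0 °C to rt, evaporate; then 14, Et3N, DMAP (cat.), CH2Cl2, rt to 40 °C
Reagents that add atoms: oxalyl chloride, O=C(Cl)C(=O)Cl (chlorine of 18 only; no atom of it remains in 19)
Why: Acid chloride formation and DMAP-catalysed acylation provide the driving force needed for the hindered, neopentyl-type secondary alcohol, and because only the O–H bond reacts the R configuration at C5 is retained.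

Step 12
Reactants: 19 silyl-protected vanillate ester
Product: 20 (1R,3E,8E)-2,2,9-trimethyl-5-methylidenecycloundeca-3,8-dien-1-yl 4-hydroxy-3-methoxybenzoate (CNP0416843.1)
Conditions: TBAF, AcOH, THF, 0 °C
Reagents that add atoms: none
Why: Fluoride-mediated desilylation cleaves aryl silyl ethers rapidly at 0 °C, and the acetic acid buffer keeps the medium mild enough for the benzoate ester, the triene and the C5 stereocentre.

Compound list
1 | 6-methylhept-5-en-2-one | CC(C)=CCCC(C)=O | starting material
2 | (E)-7-hydroxy-6-methylhept-5-en-2-one | CC(=O)CC/C=C(\C)CO | intermediate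
3 | (E)-7-(tert-butyldimethylsilyloxy)-6-methylhept-5-en-2-one | CC(=O)CC/C=C(\C)CO[Si](C)(C)C(C)(C)C | intermediate
4 | potassium (5E)-7-(tert-butyldimethylsilyloxy)-6-methylhepta-1,5-dien-2-olate | [K+].[O-]C(=C)CC/C=C(\C)CO[Si](C)(C)C(C)(C)C | intermediate
5 | (5E)-7-(tert-butyldimethylsilyloxy)-6-methylhepta-1,5-dien-2-yl trifluoromethanesulfonate | C=C(OS(=O)(=O)C(F)(F)F)CC/C=C(\C)CO[Si](C)(C)C(C)(C)C | intermediate
6 | 2,2-dimethylbut-3-enoic acid | C=CC(C)(C)C(=O)O | starting material
7 | (3E,8E)-10-(tert-butyldimethylsilyloxy)-2,2,9-trimethyl-5-methylidenedeca-3,8-dienoic acid | OC(=O)C(C)(C)/C=C/C(=C)CC/C=C(\C)CO[Si](C)(C)C(C)(C)C | intermediate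
8 | Meldrum's acid | CC1(C)OC(=O)CC(=O)O1 | starting material
9 | 5-[(3E,8E)-10-(tert-butyldimethylsilyloxy)-1-hydroxy-2,2,9-trimethyl-5-methylidenedeca-3,8-dien-1-ylidene]-2,2-dimethyl-1,3-dioxane-4,6-dione | CC1(C)OC(=O)C(=C(O)C(C)(C)/C=C/C(=C)CC/C=C(\C)CO[Si](C)(C)C(C)(C)C)C(=O)O1 | intermediate
10 | 5-[(3E,8E)-1,10-dihydroxy-2,2,9-trimethyl-5-methylidenedeca-3,8-dien-1-ylidene]-2,2-dimethyl-1,3-dioxane-4,6-dione | CC1(C)OC(=O)C(=C(O)C(C)(C)/C=C/C(=C)CC/C=C(\C)CO)C(=O)O1 | intermediate
11 | (5E,10E)-12-hydroxy-4,4,11-trimethyl-7-methylidenedodeca-1,5,10-triene-1,3-dione (acylketene) | O=C=CC(=O)C(C)(C)/C=C/C(=C)CC/C=C(\C)CO | intermediate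
12 | (6E,11E)-5,5,12-trimethyl-8-methylidene-1-oxacyclotrideca-6,11-diene-2,4-dione | C=C1/C=C/C(C)(C)C(=O)CC(=O)OC/C(C)=C/CC1 | intermediate
13 | (3E,8E)-2,2,9-trimethyl-5-methylidenecycloundeca-3,8-dien-1-one | C=C1/C=C/C(C)(C)C(=O)CC/C(C)=C/CC1 | intermediate
14 | (1R,3E,8E)-2,2,9-trimethyl-5-methylidenecycloundeca-3,8-dien-1-ol | C=C1/C=C/C(C)(C)[C@H](O)CC/C(C)=C/CC1 | intermediate
15 | vanillic acid | COc1cc(C(=O)O)ccc1O | starting material
16 | tert-butyldimethylsilyl 4-(tert-butyldimethylsilyloxy)-3-methoxybenzoate | COc1cc(C(=O)O[Si](C)(C)C(C)(C)C)ccc1O[Si](C)(C)C(C)(C)C | intermediate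
17 | 4-(tert-butyldimethylsilyloxy)-3-methoxybenzoic acid | COc1cc(C(=O)O)ccc1O[Si](C)(C)C(C)(C)C | intermediate
18 | 4-(tert-butyldimethylsilyloxy)-3-methoxybenzoyl chloride | COc1cc(C(=O)Cl)ccc1O[Si](C)(C)C(C)(C)C | intermediate
19 | (1R,3E,8E)-2,2,9-trimethyl-5-methylidenecycloundeca-3,8-dien-1-yl 4-(tert-butyldimethylsilyloxy)-3-methoxybenzoate | C=C1/C=C/C(C)(C)[C@H](OC(=O)c2ccc(O[Si](C)(C)C(C)(C)C)c(OC)c2)CC/C(C)=C/CC1 | intermediate
20 | (1R,3E,8E)-2,2,9-trimethyl-5-methylidenecycloundeca-3,8-dien-1-yl 4-hydroxy-3-methoxybenzoate | C=C1/C=C/C(C)(C)[C@H](OC(=O)c2ccc(O)c(OC)c2)CC/C(C)=C/CC1 | target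

Total step count: 12. Longest linear sequence: 11 (steps 1–9, 11 and 12); step 10 is a one-step side branch.

Steps most likely to fail

Step 8. After ionisation, several processes can overtake transannular C–C bond formation:
- intermolecular allylation leading to oligomers
- β-hydride loss from the π-allyl unit together with protonation of the enolate
- syn–anti exchange that erodes the alkene geometry

The fallback sets out from 10, returns at 13, and forms the same C6–C7 bond with a stabilised nucleophile that keeps its ester until the ring is closed. Heating 10 in methanol intercepts the acylketene with solvent and gives methyl (5E,10E)-12-hydroxy-4,4,11-trimethyl-7-methylidene-3-oxododeca-5,10-dienoate F1. Methyl chloroformate and pyridine convert it into methyl (5E,10E)-12-(methoxycarbonyloxy)-4,4,11-trimethyl-7-methylidene-3-oxododeca-5,10-dienoate F2. Pd(PPh3)4/dppe in refluxing THF at high dilution carries out a classical neutral Tsuji–Trost macrocyclisation to racemic methyl (4E,9E)-3,3,10-trimethyl-6-methylidene-2-oxocycloundeca-4,9-diene-1-carboxylate F3. Krapcho demethoxycarbonylation (LiCl, wet DMSO, heat) then delivers 13.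

Step 4. Insertion into the unactivated, neopentyl-type alkene may be sluggish. Hydrolysis or reduction of the enol triflate, or cyclisation of the alkenylpalladium species onto the C8=C9 alkene, could then take over. The fallback sets out from 5, returns at 7, and replaces alkene insertion by transmetalation. Commercial methyl 2,2-dimethylbut-3-ynoate (C#CC(C)(C)C(=O)OC) is hydroborated with pinacolborane (Cp2ZrHCl cat.) to methyl (E)-2,2-dimethyl-4-(4,4,5,5-tetramethyl-1,3,2-dioxaborolan-2-yl)but-3-enoate F4. Suzuki–Miyaura coupling with 5 (PdCl2(dppf), K3PO4, THF–H2O) gives methyl (3E,8E)-10-(tert-butyldimethylsilyloxy)-2,2,9-trimethyl-5-methylidenedeca-3,8-dienoate F5. Saponification with LiOH in warm THF–MeOH–H2O gives 7.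

Step 7. The unprotected acyl Meldrum's acid may break down during handling, and acylketene oligomerisation may compete with closure of a 13-membered ring that holds two E alkenes. The fallback sets out from 9, returns at 12, and moves to a storable acyl donor that is activated by a thiophilic metal at room temperature. Heating 9 with 2-methylpropane-2-thiol in toluene gives S-tert-butyl (5E,10E)-12-(tert-butyldimethylsilyloxy)-4,4,11-trimethyl-7-methylidene-3-oxododeca-5,10-dienethioate F6, which can be chromatographed. HF·pyridine frees S-tert-butyl (5E,10E)-12-hydroxy-4,4,11-trimethyl-7-methylidene-3-oxododeca-5,10-dienethioate F7. Silver(I) trifluoroacetate in THF at high dilution promotes the thioester macrolactonisation to 12.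

Further compounds
F1 | step 8 | methyl (5E,10E)-12-hydroxy-4,4,11-trimethyl-7-methylidene-3-oxododeca-5,10-dienoate | COC(=O)CC(=O)C(C)(C)/C=C/C(=C)CC/C=C(\C)CO
F2 | step 8 | methyl (5E,10E)-12-(methoxycarbonyloxy)-4,4,11-trimethyl-7-methylidene-3-oxododeca-5,10-dienoate | COC(=O)CC(=O)C(C)(C)/C=C/C(=C)CC/C=C(\C)COC(=O)OC
F3 | step 8 | methyl (4E,9E)-3,3,10-trimethyl-6-methylidene-2-oxocycloundeca-4,9-diene-1-carboxylate (racemic) | C=C1/C=C/C(C)(C)C(=O)C(C(=O)OC)C/C(C)=C/CC1
F4 | step 4 | methyl (E)-2,2-dimethyl-4-(4,4,5,5-tetramethyl-1,3,2-dioxaborolan-2-yl)but-3-enoate | COC(=O)C(C)(C)/C=C/B1OC(C)(C)C(C)(C)O1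
F5 | step 4 | methyl (3E,8E)-10-(tert-butyldimethylsilyloxy)-2,2,9-trimethyl-5-methylidenedeca-3,8-dienoate | COC(=O)C(C)(C)/C=C/C(=C)CC/C=C(\C)CO[Si](C)(C)C(C)(C)C
F6 | step 7 | S-tert-butyl (5E,10E)-12-(tert-butyldimethylsilyloxy)-4,4,11-trimethyl-7-methylidene-3-oxododeca-5,10-dienethioate | CC(C)(C)SC(=O)CC(=O)C(C)(C)/C=C/C(=C)CC/C=C(\C)CO[Si](C)(C)C(C)(C)C
F7 | step 7 | S-tert-butyl (5E,10E)-12-hydroxy-4,4,11-trimethyl-7-methylidene-3-oxododeca-5,10-dienethioate | CC(C)(C)SC(=O)CC(=O)C(C)(C)/C=C/C(=C)CC/C=C(\C)CO
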